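**Strategy.** The chain is numbered C1 (carboxyl) to C19; ring A is the oxane (O, C3–C7). Everything rests on cutting the C9–C10 single bond in the middle of the C8=C9–C10=C11 diene, the only link between ring A and the epoxide-bearing chain. A Suzuki–Miyaura coupling joins the ring A (E)-alkenyl iodide (C1–C9, three stereocentres, methyl ester) with the (E)-alkenyl pinacol boronate (C10–C19, four stereocentres, free C18 hydroxyl) and builds the diene in one operation with both alkene geometries retained and no protecting groups. The C18 hydroxyl then directs epoxidation of C14=C15, and ester hydrolysis completes the synthesis.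

Key step: step 17

Remark: (R)-2-(benzoyloxy)pentan-3-one is taken as not purchasable and is made from methyl (R)-lactate; all other starting materials and reagents are catalogue chemicals.

**Ring A fragment (C1–C9)**

Step 1
Reactants: 1 propargyl alcohol
Product: 3 (E)-3-iodo-2-methylprop-2-en-1-ol, via alkenylalane 2 (not isolated)
Conditions: AlMe3, Cp2ZrCl2 (cat.), CH2Cl2, 0 °C to rt; then I2, THF, −30 to 0 °C
Reagents that add atoms: trimethylaluminium, C[Al](C)C; iodine, II
Why: Zirconium-catalysed Negishi carboalumination adds methyl and aluminium syn across the alkyne with methyl on the internal carbon, and iodinolysis of the alkenyl–aluminium bond with retention should fix the E geometry of the future C8=C9 unit.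

Step 2
Reactants: 3 (E)-3-iodo-2-methylprop-2-en-1-ol
Product: 4 (E)-3-iodo-2-methylprop-2-enal
Conditions: MnO2, CH2Cl2, rt
Reagents that add atoms: none
Why: Allylic alcohol oxidation with MnO2 should stop at the enal and leave the alkenyl iodide and its geometry untouched.

Step 3
Reactants: 4 (E)-3-iodo-2-methylprop-2-enal
Product: 5 (1E,3S,4S)-1-iodo-2,4-dimethylhexa-1,5-dien-3-ol
Conditions: trans-2-butene, KOtBu, nBuLi, THF, −78 to −45 °C; (−)-Ipc2BOMe, then BF3·OEt2, −78 °C; then 4, −78 °C; NaOH, H2O2, rt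
Reagents that add atoms: trans-2-butene, C/C=C/C
Why: Asymmetric crotylboration through a closed chair transition state should give the anti C6/C7 relationship from the (E)-crotyl group, while the isopinocampheyl ligands derived from (+)-α-pinene direct attack on the Si face of the aldehyde to set (3S,4S).

Step 4
Reactants: 5 (1E,3S,4S)-1-iodo-2,4-dimethylhexa-1,5-dien-3-ol; 6 crotonaldehyde
Product: 7 (2E,4S,5S,6E)-5-hydroxy-7-iodo-4,6-dimethylhepta-2,6-dienal
Conditions: second-generation Hoveyda–Grubbs catalyst (cat.), CH2Cl2, 40 °C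
Reagents that add atoms: none
Why: Olefin cross-metathesis of the terminal alkene with the enal partner should be E-selective, the trisubstituted iodoalkene being inert to the ruthenium carbene.

Step 5
Reactants: 7 (2E,4S,5S,6E)-5-hydroxy-7-iodo-4,6-dimethylhepta-2,6-dienal
Product: 9 (5S,6S)-6-[(E)-1-iodoprop-1-en-2-yl]-5-methyloxan-2-ol (anomer mixture), via open-chain hydroxy aldehyde 8 (not isolated)
Conditions: [(Ph3P)CuH]6, H2O, benzene, rt
Reagents that add atoms: none
Why: Copper hydride conjugate reduction should saturate only the enal C=C, and the resulting δ-hydroxy aldehyde should close spontaneously to the six-membered lactol without touching C6 or C7.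

Step 6
Reactants: 9 (5S,6S)-6-[(E)-1-iodoprop-1-en-2-yl]-5-methyloxan-2-ol
Product: 11 methyl 2-[(2R,5S,6S)-6-[(E)-1-iodoprop-1-en-2-yl]-5-methyloxan-2-yl]acetate, via hydroxy enoate 10 (not isolated)
Conditions: Ph3P=CHCO2Me, toluene, 90 °C; then DBU, 90 °C
Reagents that add atoms: methyl (triphenylphosphoranylidene)acetate, COC(=O)C=P(c1ccccc1)(c1ccccc1)c1ccccc1
Why: Wittig olefination of the lactol gives the (E)-enoate, and reversible base-mediated intramolecular oxa-Michael addition (6-exo-trig) should settle on the all-equatorial 2,6-cis oxane, so C3 is set under thermodynamic control by C6 and C7.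

**Side-chain fragment (C10–C19)**

Step 7
Reactants: 12 methyl (R)-lactate
Product: 13 (2R)-2-hydroxy-N-methoxy-N-methylpropanamide
Conditions: MeNH(OMe)·HCl, iPrMgCl, THF, −20 to 0 °C
Reagents that add atoms: N,O-dimethylhydroxylamine hydrochloride, CNOC.Cl
Why: Aminolysis of the ester by the magnesium amide (Weinreb amide formation) should proceed without touching the C18 stereocentre.

Step 8
Reactants: 13 (2R)-2-hydroxy-N-methoxy-N-methylpropanamide
Product: 14 (2R)-2-hydroxypentan-3-one
Conditions: EtMgBr, THF, 0 °C to rt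
Reagents that add atoms: ethylmagnesium bromide, CC[Mg]Br
Why: Grignard addition to the Weinreb amide should stop at the ketone because the magnesium chelate survives until work-up.

Step 9
Reactants: 14 (2R)-2-hydroxypentan-3-one
Product: 15 (2R)-3-oxopentan-2-yl benzoate
Conditions: (PhCO)2O, DMAP (cat.), iPr2NEt, CH2Cl2, rt
Reagents that add atoms: benzoic anhydride, O=C(OC(=O)c1ccccc1)c1ccccc1
Why: DMAP-catalysed acylation of the secondary alcohol installs the benzoate needed to steer the following aldol.

Step 10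
Reactants: 15 (2R)-3-oxopentan-2-yl benzoate; 16 methacrolein
Product: 18 (2R,4S,5R)-5-hydroxy-4,6-dimethyl-3-oxohept-6-en-2-yl benzoate, via enol borinate 17 (not isolated)
Conditions: Cy2BCl, Me2NEt, Et2O, −78 to 0 °C; then 16, −78 to −20 °C; H2O2, MeOH, pH 7 buffer, 0 °C
Reagents that add atoms: none
Why: Boron-mediated anti-aldol reaction: the (E)-enol borinate reacts through a chair transition state to give the anti C15/C16 relationship, and the α'-benzoyloxy stereocentre (benzoate carbonyl hydrogen-bonded to the formyl hydrogen) should select the enolate face so that C16 and C15 are set as (4S,5R).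

Step 11
Reactants: 18 (2R,4S,5R)-5-hydroxy-4,6-dimethyl-3-oxohept-6-en-2-yl benzoate; 19 propanal
Product: 20 (2R,3R,4R,5R)-3-hydroxy-4,6-dimethyl-5-(propanoyloxy)hept-6-en-2-yl benzoate
Conditions: SmI2 (cat., premixed with 19), THF, −10 °C
Reagents that add atoms: none
Why: Evans–Tishchenko reduction: the hemiacetal of the C15 hydroxyl with propanal delivers hydride intramolecularly within a trivalent samarium chelate, which should set the 1,3-anti C17 alcohol and leave the C15 oxygen as the propanoate needed for step 13.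

Step 12
Reactants: 20 (2R,3R,4R,5R)-3-hydroxy-4,6-dimethyl-5-(propanoyloxy)hept-6-en-2-yl benzoate
Product: 21 (2R,3R,4S,5R)-3-methoxy-4,6-dimethyl-5-(propanoyloxy)hept-6-en-2-yl benzoate
Conditions: Me3OBF4, 1,8-bis(dimethylamino)naphthalene, CH2Cl2, 0 °C to rt
Reagents that add atoms: trimethyloxonium tetrafluoroborate, C[O+](C)C.F[B-](F)(F)F
Why: O-Methylation with an oxonium salt and a hindered non-nucleophilic base is mild enough to avoid acyl migration and touches no stereocentre.

Step 13
Reactants: 21 (2R,3R,4S,5R)-3-methoxy-4,6-dimethyl-5-(propanoyloxy)hept-6-en-2-yl benzoate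
Product: 24 (2S,4E,6S,7R,8R)-8-(benzoyloxy)-7-methoxy-2,4,6-trimethylnon-4-enoic acid, via silyl ketene acetal 22 (not isolated), via trimethylsilyl ester 23 (not isolated)
Conditions: LiN(iPr)2, Me3SiCl, Et3N, THF, −78 °C to rt; then 1 M HCl
Reagents that add atoms: none
Why: Ireland–Claisen rearrangement: kinetic enolisation gives the E(O)-enolate (methyl trans to OSiMe3), and the chair transition state with the C16 branch equatorial should transfer the C15 configuration to C12 (S) and create the C14=C15 alkene as E.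

Step 14
Reactants: 24 (2S,4E,6S,7R,8R)-8-(benzoyloxy)-7-methoxy-2,4,6-trimethylnon-4-enoic acid
Product: 25 (2S,4E,6S,7R,8R)-7-methoxy-2,4,6-trimethylnon-4-ene-1,8-diol
Conditions: LiAlH4, THF, 0 °C to rt
Reagents that add atoms: none
Why: Hydride reduction should convert the acid into the primary alcohol and remove the benzoate in the same operation, leaving the isolated alkene and all stereocentres intact.

Step 15
Reactants: 25 (2S,4E,6S,7R,8R)-7-methoxy-2,4,6-trimethylnon-4-ene-1,8-diol
Product: 26 (2S,4E,6S,7R,8R)-8-hydroxy-7-methoxy-2,4,6-trimethylnon-4-enal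
Conditions: TEMPO (cat.), PhI(OAc)2, CH2Cl2, rt
Reagents that add atoms: none
Why: Oxoammonium-mediated oxidation is selective for the primary over the secondary alcohol and, being neutral, should not epimerise C12.

Step 16
Reactants: 26 (2S,4E,6S,7R,8R)-8-hydroxy-7-methoxy-2,4,6-trimethylnon-4-enal
Product: 27 (2R,3R,4S,5E,8S,9E)-3-methoxy-4,6,8-trimethyl-10-(4,4,5,5-tetramethyl-1,3,2-dioxaborolan-2-yl)deca-5,9-dien-2-ol
Conditions: CrCl2, LiI, Cl2CHBpin, THF, rt
Reagents that add atoms: 2-(dichloromethyl)-4,4,5,5-tetramethyl-1,3,2-dioxaborolane, ClC(Cl)B1OC(C)(C)C(C)(C)O1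
Why: Takai–Utimoto olefination with the geminal dichromium reagent should give the (E)-alkenyl boronate (C10=C11) under neutral conditions that tolerate the free hydroxyl and the α-stereocentre.

**Fragment union and completion**

Step 17
Reactants: 11 methyl 2-[(2R,5S,6S)-6-[(E)-1-iodoprop-1-en-2-yl]-5-methyloxan-2-yl]acetate; 27 (2R,3R,4S,5E,8S,9E)-3-methoxy-4,6,8-trimethyl-10-(4,4,5,5-tetramethyl-1,3,2-dioxaborolan-2-yl)deca-5,9-dien-2-ol
Product: 28 methyl 2-[(2R,5S,6S)-6-[(2E,4E,6S,8E,10S,11R,12R)-12-hydroxy-11-methoxy-6,8,10-trimethyltrideca-2,4,8-trien-2-yl]-5-methyloxan-2-yl]acetate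
Conditions: Pd(PPh3)4 (cat.), Cs2CO3, THF/H2O, 55 °C
Reagents that add atoms: none
Why: Suzuki–Miyaura alkenyl–alkenyl coupling: zerovalent palladium inserts into the C9–I bond of 11 with retention, the boronate 27 activated by aqueous carbonate transfers its C10 alkenyl group with retention, and reductive elimination forms the C9–C10 bond. The closest known reaction type is the palladium-catalysed coupling of (E)-alkenyl iodides with (E)-alkenyl pinacol boronates to give conjugated dienes. No ring is closed and no stereocentre is created; the stereochemical elements are the two alkene geometries (8E, 10E), each carried over unchanged from its fragment. The step needs chemoselectivity for the single C–I and single C–B bond in the presence of a free secondary alcohol, a methyl ester, an allylic ether and a trisubstituted alkene, all of which are inert to the catalyst under mildly basic conditions. Protodeboronation and geometric isomerisation should be limited because both partners are α-branched and the temperature is moderate.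

Step 18
Reactants: 28 methyl 2-[(2R,5S,6S)-6-[(2E,4E,6S,8E,10S,11R,12R)-12-hydroxy-11-methoxy-6,8,10-trimethyltrideca-2,4,8-trien-2-yl]-5-methyloxan-2-yl]acetate
Product: 29 methyl 2-[(2R,5S,6S)-6-[(2E,4E,6S)-7-[(2R,3R)-3-[(2R,3R,4R)-4-hydroxy-3-methoxypentan-2-yl]-2-methyloxiran-2-yl]-6-methylhepta-2,4-dien-2-yl]-5-methyloxan-2-yl]acetate
Conditions: VO(acac)2 (cat.), tBuOOH, CH2Cl2, −15 °C
Reagents that add atoms: tert-butyl hydroperoxide, CC(C)(C)OO
Why: Hydroxyl-directed vanadium-catalysed epoxidation: the C18 vanadate ester should deliver oxygen to the bishomoallylic C14=C15 alkene through a chair-like transition state with the C16 methyl and C17 methoxy groups pseudo-equatorial, setting (14R,15R), while the undirected diene is left alone.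

Step 19
Reactants: 29 herboxidiene methyl ester
Product: 30 herboxidiene, 2-[(2R,5S,6S)-6-[(2E,4E,6S)-7-[(2R,3R)-3-[(2R,3R,4R)-4-hydroxy-3-methoxypentan-2-yl]-2-methyloxiran-2-yl]-6-methylhepta-2,4-dien-2-yl]-5-methyloxan-2-yl]acetic acid
Conditions: Me3SnOH, ClCH2CH2Cl, 80 °C; then aq. KHSO4
Reagents that add atoms: trimethyltin hydroxide, C[Sn](C)(C)O
Why: Ester hydrolysis with Me3SnOH under near-neutral conditions should free the acid while sparing the epoxide, the diene and all stereocentres.

**Compound list**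

1 | propargyl alcohol (prop-2-yn-1-ol) | C#CCO | starting material
2 | alkenylalane formed in the flask: dimethyl[(1E)-3-[(dimethylalumanyl)oxy]-2-methylprop-1-en-1-yl]alumane | C[Al](C)/C=C(\C)CO[Al](C)C | intermediate
3 | (E)-3-iodo-2-methylprop-2-en-1-ol | I/C=C(\C)CO | intermediate
4 | (E)-3-iodo-2-methylprop-2-enal | I/C=C(\C)C=O | intermediate
5 | (1E,3S,4S)-1-iodo-2,4-dimethylhexa-1,5-dien-3-ol | I/C=C(\C)[C@@H](O)[C@@H](C)C=C | intermediate
6 | crotonaldehyde, (E)-but-2-enal | C/C=C/C=O | starting material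
7 | (2E,4S,5S,6E)-5-hydroxy-7-iodo-4,6-dimethylhepta-2,6-dienal | I/C=C(\C)[C@@H](O)[C@@H](C)/C=C/C=O | intermediate
8 | open-chain hydroxy aldehyde formed in the flask: (4S,5S,6E)-5-hydroxy-7-iodo-4,6-dimethylhept-6-enal | I/C=C(\C)[C@@H](O)[C@@H](C)CCC=O | intermediate
9 | (5S,6S)-6-[(E)-1-iodoprop-1-en-2-yl]-5-methyloxan-2-ol, anomer mixture | I/C=C(\C)[C@H]1OC(O)CC[C@@H]1C | intermediate
10 | hydroxy enoate formed in the flask: methyl (2E,6S,7S,8E)-7-hydroxy-9-iodo-6,8-dimethylnona-2,8-dienoate | I/C=C(\C)[C@@H](O)[C@@H](C)CC/C=C/C(=O)OC | intermediate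
11 | methyl 2-[(2R,5S,6S)-6-[(E)-1-iodoprop-1-en-2-yl]-5-methyloxan-2-yl]acetate | I/C=C(\C)[C@H]1O[C@@H](CC(=O)OC)CC[C@@H]1C | intermediate
12 | methyl (R)-lactate, methyl (2R)-2-hydroxypropanoate | C[C@@H](O)C(=O)OC | starting material
13 | (2R)-2-hydroxy-N-methoxy-N-methylpropanamide | C[C@@H](O)C(=O)N(C)OC | intermediate
14 | (2R)-2-hydroxypentan-3-one | C[C@@H](O)C(=O)CC | intermediate
15 | (2R)-3-oxopentan-2-yl benzoate | C[C@@H](OC(=O)c1ccccc1)C(=O)CC | intermediate
16 | methacrolein, 2-methylprop-2-enal | C=C(C)C=O | starting material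
17 | enol borinate formed in the flask: (2R,3E)-3-[(dicyclohexylboranyl)oxy]pent-3-en-2-yl benzoate | C/C=C(/OB(C1CCCCC1)C1CCCCC1)[C@@H](C)OC(=O)c1ccccc1 | intermediate
18 | (2R,4S,5R)-5-hydroxy-4,6-dimethyl-3-oxohept-6-en-2-yl benzoate | C[C@@H](OC(=O)c1ccccc1)C(=O)[C@@H](C)[C@@H](O)C(C)=C | intermediate
19 | propanal | CCC=O | starting material
20 | (2R,3R,4R,5R)-3-hydroxy-4,6-dimethyl-5-(propanoyloxy)hept-6-en-2-yl benzoate | C[C@@H](OC(=O)c1ccccc1)[C@H](O)[C@@H](C)[C@@H](OC(=O)CC)C(C)=C | intermediate
21 | (2R,3R,4S,5R)-3-methoxy-4,6-dimethyl-5-(propanoyloxy)hept-6-en-2-yl benzoate | C[C@@H](OC(=O)c1ccccc1)[C@H](OC)[C@@H](C)[C@@H](OC(=O)CC)C(C)=C | intermediate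
22 | silyl ketene acetal formed in the flask: (E)-O-trimethylsilyl ketene acetal of 21, methyl trans to OSiMe3 | C[C@@H](OC(=O)c1ccccc1)[C@H](OC)[C@@H](C)[C@@H](O/C(O[Si](C)(C)C)=C\C)C(C)=C | intermediate
23 | trimethylsilyl ester formed in the flask: trimethylsilyl (2S,4E,6S,7R,8R)-8-(benzoyloxy)-7-methoxy-2,4,6-trimethylnon-4-enoate | C[C@@H](OC(=O)c1ccccc1)[C@H](OC)[C@@H](C)/C=C(\C)C[C@H](C)C(=O)O[Si](C)(C)C | intermediate
24 | (2S,4E,6S,7R,8R)-8-(benzoyloxy)-7-methoxy-2,4,6-trimethylnon-4-enoic acid | C[C@@H](OC(=O)c1ccccc1)[C@H](OC)[C@@H](C)/C=C(\C)C[C@H](C)C(=O)O | intermediate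
25 | (2S,4E,6S,7R,8R)-7-methoxy-2,4,6-trimethylnon-4-ene-1,8-diol | C[C@@H](O)[C@H](OC)[C@@H](C)/C=C(\C)C[C@H](C)CO | intermediate
26 | (2S,4E,6S,7R,8R)-8-hydroxy-7-methoxy-2,4,6-trimethylnon-4-enal | C[C@@H](O)[C@H](OC)[C@@H](C)/C=C(\C)C[C@H](C)C=O | intermediate
27 | (2R,3R,4S,5E,8S,9E)-3-methoxy-4,6,8-trimethyl-10-(4,4,5,5-tetramethyl-1,3,2-dioxaborolan-2-yl)deca-5,9-dien-2-ol | C[C@@H](O)[C@H](OC)[C@@H](C)/C=C(\C)C[C@H](C)/C=C/B1OC(C)(C)C(C)(C)O1 | intermediate
28 | methyl 2-[(2R,5S,6S)-6-[(2E,4E,6S,8E,10S,11R,12R)-12-hydroxy-11-methoxy-6,8,10-trimethyltrideca-2,4,8-trien-2-yl]-5-methyloxan-2-yl]acetate | C[C@@H](O)[C@H](OC)[C@@H](C)/C=C(\C)C[C@H](C)/C=C/C=C(\C)[C@H]1O[C@@H](CC(=O)OC)CC[C@@H]1C | intermediate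
29 | herboxidiene methyl ester | C[C@@H](O)[C@H](OC)[C@@H](C)[C@H]1O[C@]1(C)C[C@H](C)/C=C/C=C(\C)[C@H]2O[C@@H](CC(=O)OC)CC[C@@H]2C | intermediate
30 | herboxidiene | C[C@@H](O)[C@H](OC)[C@@H](C)[C@H]1O[C@]1(C)C[C@H](C)/C=C/C=C(\C)[C@H]2O[C@@H](CC(=O)O)CC[C@@H]2C | target

**Step count**

Total steps: 19. Longest linear sequence: 13 steps (steps 7–16, then 17–19); the ring A branch is 6 steps (steps 1–6) before the union.

**Steps most likely to fail**

Step 5. The risk is competing 1,2-reduction of the aldehyde or hydrodeiodination of the alkenyl iodide by copper hydride, which would erode the handle needed for step 17. The fallback sets out from 5 and saturates a non-conjugated alkene with diimide instead. Cross-metathesis of 5 with acrolein diethyl acetal (second-generation Hoveyda–Grubbs catalyst, CH2Cl2, 40 °C) should give (1E,3S,4S,5E)-7,7-diethoxy-1-iodo-2,4-dimethylhepta-1,5-dien-3-ol F1. Diimide generated from 2-nitrobenzenesulfonyl hydrazide and Et3N should reduce only the disubstituted alkene and give (1E,3S,4S)-7,7-diethoxy-1-iodo-2,4-dimethylhept-1-en-3-ol F2. Mild aqueous acid (pyridinium p-toluenesulfonate, acetone/H2O) should then unmask the aldehyde, which closes to lactol 9, where the route is rejoined.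

Step 13. The risk is incomplete control of enolate geometry, which would erode selectivity at C12, together with attack of the amide base on the benzoate. The fallback sets out from 21 and fixes the ketene acetal geometry by allylic strain in a neutral, thermal rearrangement. Methanolysis of both esters (K2CO3, MeOH) should give (2R,3R,4S,5R)-3-methoxy-4,6-dimethylhept-6-ene-2,5-diol F3. Eschenmoser–Claisen rearrangement of its allylic C15 hydroxyl with N,N-dimethylpropanamide dimethyl acetal (xylene, 140 °C) should pass through the (Z)-ketene N,O-acetal and the same chair as in step 13 to give (2S,4E,6S,7R,8R)-8-hydroxy-7-methoxy-N,N,2,4,6-pentamethylnon-4-enamide F4. Reduction of the amide with LiH2NBH3 (THF, 0 °C to rt) should give the primary alcohol 25, where the route is rejoined; any propanoate formed at the C18 hydroxyl is cleaved in the same reduction.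

Step 17. The risk is protodeboronation of the alkenyl boronate or slow transmetalation, with loss of diene geometry on prolonged heating. The fallback sets out from 26 and replaces the boron partner by a tin partner. Seyferth–Gilbert homologation with dimethyl (1-diazo-2-oxopropyl)phosphonate (K2CO3, MeOH) should give (2R,3R,4S,5E,8S)-3-methoxy-4,6,8-trimethyldec-5-en-9-yn-2-ol F5. Palladium-catalysed hydrostannation (Bu3SnH, Pd(PPh3)2Cl2 cat., THF, 0 °C) should give (2R,3R,4S,5E,8S,9E)-3-methoxy-4,6,8-trimethyl-10-(tributylstannyl)deca-5,9-dien-2-ol F6. Stille coupling of F6 with 11 (Pd2(dba)3, AsPh3, N-methylpyrrolidone, rt) should form the same C9–C10 bond and give 28, where the route is rejoined.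

**Further compounds**

F1 | step 5 | (1E,3S,4S,5E)-7,7-diethoxy-1-iodo-2,4-dimethylhepta-1,5-dien-3-ol | I/C=C(\C)[C@@H](O)[C@@H](C)/C=C/C(OCC)OCC
F2 | step 5 | (1E,3S,4S)-7,7-diethoxy-1-iodo-2,4-dimethylhept-1-en-3-ol | I/C=C(\C)[C@@H](O)[C@@H](C)CCC(OCC)OCC
F3 | step 13 | (2R,3R,4S,5R)-3-methoxy-4,6-dimethylhept-6-ene-2,5-diol | C[C@@H](O)[C@H](OC)[C@@H](C)[C@@H](O)C(C)=C
F4 | step 13 | (2S,4E,6S,7R,8R)-8-hydroxy-7-methoxy-N,N,2,4,6-pentamethylnon-4-enamide | C[C@@H](O)[C@H](OC)[C@@H](C)/C=C(\C)C[C@H](C)C(=O)N(C)C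
F5 | step 17 | (2R,3R,4S,5E,8S)-3-methoxy-4,6,8-trimethyldec-5-en-9-yn-2-ol | C[C@@H](O)[C@H](OC)[C@@H](C)/C=C(\C)C[C@H](C)C#C
F6 | step 17 | (2R,3R,4S,5E,8S,9E)-3-methoxy-4,6,8-trimethyl-10-(tributylstannyl)deca-5,9-dien-2-ol | C[C@@H](O)[C@H](OC)[C@@H](C)/C=C(\C)C[C@H](C)/C=C/[Sn](CCCC)(CCCC)CCCC
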